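**Retrosynthetic overview**
1. Feature: ring B of the target carries the ether oxygen on C4', OMe on C3' and C5', and the chain C7'–C8'–C9' on C1'. This is the skeleton of 4-allyl-2,6-dimethoxyphenol, which lacks only the oxygen on C9' and has its alkene at C8'=C9' instead of C7'=C8'.
2. Last disconnection, C9'–O: the E-allylic alcohol comes from its acetate. The acetate comes from the allylarene ketone by palladium-catalysed allylic C–H acetoxylation with alkene transposition.
3. Before that, the C7–C1 bond (carbonyl to ring A) comes from a Weinreb amide and 3,4,5-trimethoxyphenylmagnesium bromide.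
4. First, the C8–O bond comes from SN2 inversion of the triflate of ethyl (S)-lactate by the phenolate, which sets the R centre at C8.
5. Ring order: no ring is formed; rings A and B are both bought as arenes.

Key step: step 5

Remark on the chemistry: neolignan numbering is used. Ring A is 3,4,5-trimethoxyphenyl, C7 is the carbonyl carbon, C8 the stereocentre and C9 its methyl group; ring B atoms are primed. The target SMILES reads as R at C8 (O-aryl > C7 > C9 > H). Enantiomeric purity should be checked by chiral HPLC at 5, 10, 12 and 13.

**Route**

Step 1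
Reactants: 1 ethyl (S)-lactate
Product: 2 ethyl (S)-2-[(trifluoromethylsulfonyl)oxy]propanoate
Conditions: Tf2O (1.05 equiv), 2,6-lutidine (1.1 equiv), CH2Cl2, −78 → 0 °C; used promptly
Reagents that add atoms: trifluoromethanesulfonic anhydride, O=S(=O)(OS(=O)(=O)C(F)(F)F)C(F)(F)F
Why: O-sulfonylation of a secondary alcohol with triflic anhydride and a hindered pyridine base touches only the O–H bond, so the S configuration at C8 passes unchanged into a leaving group reactive enough for a clean low-temperature SN2 step.

Step 2
Reactants: 2 ethyl (S)-2-[(trifluoromethylsulfonyl)oxy]propanoate; 3 4-allyl-2,6-dimethoxyphenol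
Product: 5 ethyl (R)-2-(4-allyl-2,6-dimethoxyphenoxy)propanoate, via potassium 4-allyl-2,6-dimethoxyphenolate 4 (not isolated)
Conditions: 3 (1.05 equiv), K2CO3 (1.5 equiv), MeCN, rt; then 2, 0 °C → rt
Reagents that add atoms: none
Why: In this Williamson-type SN2 etherification, phenolate 4 attacks C8 of the α-triflyloxy ester from the back side and inverts the S centre to the R centre of the target, and the very reactive triflate lets the hindered 2,6-dimethoxyphenolate react at or below room temperature, where elimination and enolisation do not compete.

Step 3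
Reactants: 5 ethyl (R)-2-(4-allyl-2,6-dimethoxyphenoxy)propanoate
Product: 6 (R)-2-(4-allyl-2,6-dimethoxyphenoxy)-N-methoxy-N-methylpropanamide
Conditions: MeNH(OMe)·HCl (1.5 equiv), iPrMgCl (3.0 equiv), THF, −20 → −5 °C; then cold 1 M HCl
Reagents that add atoms: N,O-dimethylhydroxylamine hydrochloride, CNOC.Cl
Why: This is a Weinreb amide synthesis by aminolysis of the ester with the chloromagnesium amide made in the flask; acyl substitution at −20 °C is much faster than deprotonation at C8, so the R centre is carried through untouched, and the allyl group and aryl ethers are inert.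

Step 4
Reactants: 6 (R)-2-(4-allyl-2,6-dimethoxyphenoxy)-N-methoxy-N-methylpropanamide; 7 5-bromo-1,2,3-trimethoxybenzene
Product: 10 (R)-2-(4-allyl-2,6-dimethoxyphenoxy)-1-(3,4,5-trimethoxyphenyl)propan-1-one, via 3,4,5-trimethoxyphenylmagnesium bromide 8 (not isolated), via bromomagnesium hemiaminal chelate 9 (not isolated)
Conditions: 7 (1.5 equiv), Mg turnings (1.8 equiv, started with a crystal of iodine), THF, reflux; then 6, THF, −20 → 0 °C; then cold 1 M HCl
Reagents that add atoms: none
Why: In this Weinreb ketone synthesis, aryl Grignard reagent 8 adds once to the amide to give the five-membered magnesium chelate 9, which neither collapses nor enolises in the basic medium and releases ketone 10 only in the cold acidic quench, so over-addition is excluded and the base-sensitive R centre at C8 never meets the organometallic as a ketone.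

Step 5
Reactants: 10 (R)-2-(4-allyl-2,6-dimethoxyphenoxy)-1-(3,4,5-trimethoxyphenyl)propan-1-one; 11 acetic acid
Product: 12 (E)-3-{3,5-dimethoxy-4-[(R)-1-oxo-1-(3,4,5-trimethoxyphenyl)propan-2-yloxy]phenyl}allyl acetate
Conditions: Pd(OAc)2 (10 mol %), 1,4-benzoquinone (2 equiv), 4 Å MS, DMSO/AcOH (1:1), 40 °C, 48 h
Reagents that add atoms: acetic acid (11), CC(=O)O
Why: DMSO-ligated divalent palladium binds the terminal C8'=C9' alkene and, with acetate as internal base, cleaves a C7'–H bond that is both allylic and benzylic to give a syn-1-aryl-π-allylpalladium acetate; acetate is then delivered to the unsubstituted terminus C9', and benzoquinone reoxidises the released zerovalent palladium and ends as hydroquinone. The closest known reaction type is this very one, the sulfoxide-promoted linear allylic C–H acetoxylation of terminal alkenes, which is established for allylarenes giving E-cinnamyl acetates. No ring closes and no stereocentre is made; the only new stereoelement, the E-C7'=C8' alkene, follows from the syn geometry of the aryl-substituted π-allyl unit. The step needs linear over branched acetate, and C–H cleavage over Wacker-type oxypalladation and over mere isomerisation to the propenylarene: attack at C9' is favoured because it is the less hindered terminus and leaves the alkene conjugated with electron-rich ring B, while the sulfoxide ligand steers palladium from oxypalladation towards C–H cleavage. Site selectivity is secured by the substrate, since C7'H2 is its only allylic position and it carries no free O–H or N–H group. The R centre at C8 should persist because the medium holds no base stronger than hydrogen-bonded acetate and no strong acid, and the temperature stays at 40 °C.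

Step 6
Reactants: 12 (E)-3-{3,5-dimethoxy-4-[(R)-1-oxo-1-(3,4,5-trimethoxyphenyl)propan-2-yloxy]phenyl}allyl acetate
Product: 13 (R)-2-{4-[(E)-3-hydroxyprop-1-en-1-yl]-2,6-dimethoxyphenoxy}-1-(3,4,5-trimethoxyphenyl)propan-1-one (target)
Conditions: immobilised Candida antarctica lipase B, MeOH (5 equiv, in portions), MTBE/toluene, 30 °C
Reagents that add atoms: none
Why: Lipase-catalysed transesterification (acyl-enzyme mechanism of a serine hydrolase) moves the acetyl group of the unhindered primary allylic acetate to methanol at neutral pH, so neither base-induced enolisation at C8 nor acid-induced ionisation of the electron-rich cinnamyl C9'–O bond can occur, and the E alkene and the R centre reach the target unchanged.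

**Compound list**
1 | ethyl (S)-lactate | CCOC(=O)[C@H](C)O | starting material
2 | ethyl (S)-2-[(trifluoromethylsulfonyl)oxy]propanoate | CCOC(=O)[C@H](C)OS(=O)(=O)C(F)(F)F | intermediate
3 | 4-allyl-2,6-dimethoxyphenol | C=CCc1cc(OC)c(O)c(OC)c1 | starting material
4 | potassium 4-allyl-2,6-dimethoxyphenolate (not isolated) | C=CCc1cc(OC)c([O-])c(OC)c1.[K+] | intermediate
5 | ethyl (R)-2-(4-allyl-2,6-dimethoxyphenoxy)propanoate | CCOC(=O)[C@@H](C)Oc1c(OC)cc(CC=C)cc1OC | intermediate
6 | (R)-2-(4-allyl-2,6-dimethoxyphenoxy)-N-methoxy-N-methylpropanamide | CON(C)C(=O)[C@@H](C)Oc1c(OC)cc(CC=C)cc1OC | intermediate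
7 | 5-bromo-1,2,3-trimethoxybenzene | COc1cc(Br)cc(OC)c1OC | starting material
8 | 3,4,5-trimethoxyphenylmagnesium bromide (not isolated) | COc1cc([Mg]Br)cc(OC)c1OC | intermediate
9 | bromomagnesium hemiaminal chelate from 6 and 8, R at C8, C7 undefined (not isolated) | COc1cc(C(O[Mg]Br)(N(C)OC)[C@@H](C)Oc2c(OC)cc(CC=C)cc2OC)cc(OC)c1OC | intermediate
10 | (R)-2-(4-allyl-2,6-dimethoxyphenoxy)-1-(3,4,5-trimethoxyphenyl)propan-1-one | COc1cc(C(=O)[C@@H](C)Oc2c(OC)cc(CC=C)cc2OC)cc(OC)c1OC | intermediate
11 | acetic acid | CC(=O)O | starting material
12 | (E)-3-{3,5-dimethoxy-4-[(R)-1-oxo-1-(3,4,5-trimethoxyphenyl)propan-2-yloxy]phenyl}allyl acetate | COc1cc(C(=O)[C@@H](C)Oc2c(OC)cc(/C=C/COC(C)=O)cc2OC)cc(OC)c1OC | intermediate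
13 | (R)-2-{4-[(E)-3-hydroxyprop-1-en-1-yl]-2,6-dimethoxyphenoxy}-1-(3,4,5-trimethoxyphenyl)propan-1-one | COc1cc(C(=O)[C@@H](C)Oc2c(OC)cc(/C=C/CO)cc2OC)cc(OC)c1OC | target

**Totals**
Total step count: 6.
Longest linear sequence: 6 steps (1 → 2 → 5 → 6 → 10 → 12 → 13). Compounds 3, 7 and 11 enter directly.

**Three steps most likely to fail**

Step 5 (key step).
- What may go wrong: oxypalladation of the terminal alkene (Wacker-type path), or plain migration of the alkene into conjugation without C–O bond formation, may outrun C–H cleavage. The catalyst may precipitate as metal before conversion is complete. The long stay in warm DMSO/AcOH may slowly erode the configuration at C8 through enolisation.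
- Fallback (isomerisation followed by cross-metathesis): it sets out from 10. The allyl group is moved into conjugation under neutral conditions with RuHCl(CO)(PPh3)3 in toluene at 80 °C, giving (R)-2-{2,6-dimethoxy-4-[(E)-prop-1-en-1-yl]phenoxy}-1-(3,4,5-trimethoxyphenyl)propan-1-one F1. This β-methylstyrene has no ortho substituent next to the alkene. It is then crossed with excess (Z)-but-2-ene-1,4-diyl diacetate using the second-generation Hoveyda–Grubbs catalyst in CH2Cl2 at 40 °C. That exchanges the ethylidene end for the acetoxyethylidene end with E selectivity, and the route is rejoined at 12.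

Step 6.
- What may go wrong: acyl transfer may be slow or incomplete because the bulky, sparingly soluble substrate is poorly accepted by the enzyme. Any harsher chemical solvolysis invites enolisation at C8 or ionisation of the cinnamyl C–O bond.
- Fallback (same C–H acetoxylation, but it and the ester cleavage are run before the ketone exists): it sets out from 6.
  - Amide 6 is treated with Pd(OAc)2, 1,4-benzoquinone and DMSO/AcOH at 40 °C to give (E)-3-{4-[(R)-1-(methoxy(methyl)amino)-1-oxopropan-2-yloxy]-3,5-dimethoxyphenyl}allyl acetate F2.
  - The α-C–H bond of F2 is far less acidic than that of the ketone, so K2CO3 in MeOH at 0 °C can safely give (R)-2-{4-[(E)-3-hydroxyprop-1-en-1-yl]-2,6-dimethoxyphenoxy}-N-methoxy-N-methylpropanamide F3.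
  - Three equivalents of 8 in THF at −20 → 0 °C first deprotonate the alcohol and then add to the amide, giving the bis(bromomagnesium) alkoxide hemiaminal adduct F4.
  - F4 keeps the carbonyl masked until a quench into cold aqueous NH4Cl, and the route is rejoined at 13.

Step 4.
- What may go wrong: magnesium insertion into the electron-rich bromide may be incomplete. The basic Grignard reagent may deprotonate C8 of the hindered amide, or trigger loss of formaldehyde from the N-methoxy group, in competition with addition. That would cost conversion and enantiomeric purity.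
- Fallback (more electrophilic acceptor, oxidation state restored afterwards): it sets out from 6.
  - Reduction with iBu2AlH in THF at −78 °C gives (R)-2-(4-allyl-2,6-dimethoxyphenoxy)propanal F5, which is used crude.
  - Addition of 8 at −78 °C, where attack on the aldehyde outruns deprotonation, gives (1RS,2R)-2-(4-allyl-2,6-dimethoxyphenoxy)-1-(3,4,5-trimethoxyphenyl)propan-1-ol F6. Its mixture at C7 is of no consequence.
  - Oxidation with Dess–Martin periodinane in CH2Cl2 at rt, under neutral conditions, rejoins the route at 10.

**Further compounds**
F1 | step 5 | (R)-2-{2,6-dimethoxy-4-[(E)-prop-1-en-1-yl]phenoxy}-1-(3,4,5-trimethoxyphenyl)propan-1-one | COc1cc(C(=O)[C@@H](C)Oc2c(OC)cc(/C=C/C)cc2OC)cc(OC)c1OC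
F2 | step 6 | (E)-3-{4-[(R)-1-(methoxy(methyl)amino)-1-oxopropan-2-yloxy]-3,5-dimethoxyphenyl}allyl acetate | CON(C)C(=O)[C@@H](C)Oc1c(OC)cc(/C=C/COC(C)=O)cc1OC
F3 | step 6 | (R)-2-{4-[(E)-3-hydroxyprop-1-en-1-yl]-2,6-dimethoxyphenoxy}-N-methoxy-N-methylpropanamide | CON(C)C(=O)[C@@H](C)Oc1c(OC)cc(/C=C/CO)cc1OC
F4 | step 6 | bis(bromomagnesium) alkoxide hemiaminal adduct | COc1cc(C(O[Mg]Br)(N(C)OC)[C@@H](C)Oc2c(OC)cc(/C=C/CO[Mg]Br)cc2OC)cc(OC)c1OC
F5 | step 4 | (R)-2-(4-allyl-2,6-dimethoxyphenoxy)propanal | O=C[C@@H](C)Oc1c(OC)cc(CC=C)cc1OC
F6 | step 4 | (1RS,2R)-2-(4-allyl-2,6-dimethoxyphenoxy)-1-(3,4,5-trimethoxyphenyl)propan-1-ol | COc1cc(C(O)[C@@H](C)Oc2c(OC)cc(CC=C)cc2OC)cc(OC)c1OC
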